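The numbers in the tables were generated by integration with made-up constants, and the scatter is random.

Amounts first. The flask held 1.70 µM of free enzyme against 0.78 µM of impurity, and I took these two amounts as the pair that matters. If each impurity takes one enzyme for good, the rate follows the working enzyme, the charge minus the impurity, which is 0.925 µM in the flask.

| flask | starting material | second substrate | free enzyme | impurity | remark |
|---|---|---|---|---|---|
| larch | 31 mM | 0.95 equiv | 0.0055 mol% | 0.39 µM | run made earlier |
| birch | 31 mM | 0.95 equiv | 0.0055 mol% | 0.58 µM | run made earlier |
| flask | 31 mM | 0.950 equiv | 0.0055 mol% | 0.78 µM |  |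

| run | time / min | target / % | starting material / % |
|---|---|---|---|
| larch | 0.500 | 7.3 | 93.1 |
| larch | 1.33 | 18.5 | 81.6 |
| larch | 2.50 | 32.7 | 66.9 |
| larch | 4.00 | 49.6 | 50.3 |
| larch | 6.00 | 67.6 | 32.7 |
| larch | 8.00 | 80.1 | 19.4 |
| birch | 0.500 | 6.0 | 94.1 |
| birch | 1.00 | 11.6 | 87.4 |
| birch | 1.50 | 17.1 | 83.0 |
| birch | 2.50 | 28.4 | 71.4 |
| birch | 4.00 | 43.9 | 56.3 |
| birch | 8.00 | 73.7 | 25.5 |

(standard deviation of a reading: 0.5 percentage points)

Larch and birch differed in their impurity, so they tested this. Their working enzyme came to 1.31 µM and 1.12 µM, a ratio of 1.17, and at 2.50 min the larch target reading over the birch one was 1.15, within the scatter. Neither run changed the second substrate, so I had no reckoning for doubling it. At 0.06 mol% the flask would have 17.8 µM working, which I reckoned as a factor of 19.2 on the rate.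

- factor on the rate of making target when 50% of the starting material are converted if second substrate is charged twice over
- factor on the rate when 50% of the starting material are converted if free enzyme is charged at 0.06 mol% instead

- steps thought possible: first complex -> loaded enzyme + first product; free enzyme + impurity -> spent catalyst; starting material + free enzyme <-> first complex; second complex -> free enzyme + target; second substrate + loaded enzyme <-> second complex
- no earlier run changes the charge of free enzyme; that part of a forecast is a guess
- no earlier run changes the charge of second substrate; that part of a forecast is a guess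

The forecast gave 1.35 (1.08 to 1.68) for the doubling and 19.3 (17.5 to 20.5) for the enzyme, reading that “the impurity appears to titrate enzyme quickly”.

    first complex → loaded enzyme + first product (k = 140 s⁻¹)
    free enzyme + impurity → spent catalyst (k = 2.30 × 10⁶ M⁻¹ s⁻¹)
    starting material + free enzyme ⇌ first complex (K = 35.0 M⁻¹, k = 89000 M⁻¹ s⁻¹)
    second complex → free enzyme + target (k = 300 s⁻¹)
    second substrate + loaded enzyme ⇌ second complex (K = 740 M⁻¹, k = 2.40 × 10⁵ M⁻¹ s⁻¹)

The doubling gave 1.02, below the forecast's range, and the enzyme change gave 19.3. In the flask at 6.00 min, spent catalyst stood at 45.7% of the catalyst charged, with impurity at 0%, and first complex, loaded enzyme, second complex and free enzyme together stood at 54.3%, against 54.4% for the working enzyme over the charge. In the flask, second complex fell back 1.1 times as fast as it went on to target at 2.73 min. Twice the second substrate multiplied the time to that conversion by 0.988.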